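Labels: ring A is the oxane (O1, C2 gem-dimethyl, C3 bromine, C6 methyl and chain). Ring B is the cyclohexane C1'–C6' (C1' chain, C4' methyl carbinol, C5' bromine). The chain is Ca(CH3)=Cb–Cc=Cd, with Ca on C1' and Cd on C6.
Cuts: Cb–Cc (alkenyl–alkenyl coupling), Ca–CH3 (methylalumination of a C1' ethynyl group), C4'–CH3, C5'–Br, then C1'–C6' and C2'–C3' of ring B. Ring A is cut at O1–C2 and C3–Br, which leads back to (S)-linalool.
Enabling feature: ring B has its carbon substituent (C1') and its oxygen (C4') in a 1,4 relation, with bromine on the adjacent C5'. A para-selective [4+2] addition of a 2-silyloxybutadiene to an acrylate gives a C4'=C5' silyl enol ether with exactly this pattern.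
Forward order: ring B closes first by cycloaddition, then it is brominated, corrected at C5', methylated at C4' and homologated to the alkyne. Ring A closes separately by bromoetherification and becomes an (E)-iodoalkene, and the halves are joined last.
Stereochemistry: C1' comes from the chiral boron catalyst and is held as the position of the enol ether double bond. C5' (axial kinetic protonation of the bromo enolate) and C4' (equatorial methyl delivery) are relayed from C1'. C6 comes from (S)-linalool, and C3 from a chair-like bromoetherification followed by separation of its epimer. Both E alkenes come from syn-carbometalation, Takai olefination and a stereoretentive coupling.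

Key step: step 2

Assumption: the facial sense in the cycloaddition is assigned from the accepted α-C–H···O binding model for acrylates on N-protonated oxazaborolidines (S catalyst, Si face of the α-carbon, R adduct). If the assay of the adduct shows the opposite sense, the equally available antipodal catalyst is used.

Step 1
Reactants: 1 but-3-en-2-one (methyl vinyl ketone)
Product: 2 2-(triisopropylsilyloxy)buta-1,3-diene
Conditions: TIPSOTf, Et3N, Et2O, 0 °C → rt
Reagents that add atoms: triisopropylsilyl triflate, CC(C)[Si](C(C)C)(C(C)C)OS(=O)(=O)C(F)(F)F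
Why: Soft enolisation (silyl triflate plus amine) can only take place at the methyl group of the enone and should give the 2-silyloxydiene, with TIPS chosen because it withstands the acidic catalyst of step 2.

Step 2
Reactants: 2 2-(triisopropylsilyloxy)buta-1,3-diene; 3 2,2,2-trifluoroethyl acrylate
Product: 4 2,2,2-trifluoroethyl (R)-4-(triisopropylsilyloxy)cyclohex-3-ene-1-carboxylate
Conditions: (S)-3,3-diphenyl-1-(o-tolyl)tetrahydro-1H,3H-pyrrolo[1,2-c][1,3,2]oxazaborole (10 mol %), HN(SO2CF3)2 (8 mol %), CH2Cl2, −78 → −20 °C
Reagents that add atoms: none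
Why: The N-protonated oxazaborolidine binds the acrylate carbonyl at boron through the lone pair syn to the vinyl group, an α-C–H···O contact to the ring oxygen holds the s-trans enoate over the neighbouring phenyl group, and the diene adds in a concerted but asynchronous [4+2] process in which C2'–C3' (acrylate β-carbon to the nucleophilic CH2 next to C–OSi) runs ahead of C1'–C6'. The closest known reaction type is the oxazaborolidinium-catalysed enantioselective Diels–Alder reaction of 2-silyloxybutadienes and other simple dienes with trifluoroethyl acrylate, so this is an application of known chemistry. Ring B closes as a six-membered carbocycle by suprafacial addition of the s-cis diene to the alkene, both σ-bonds arising in the same step. C1', the only new stereocentre, is controlled by the catalyst: the phenyl group covers the Re face of the α-carbon, the diene reaches the Si face, and the R configuration results. The step needs para regioselectivity, which the silyloxy group secures by placing the largest HOMO coefficient on the adjacent terminal CH2 and pairing it with the β-carbon, while endo/exo selectivity is irrelevant because no second stereocentre forms. The bulky TIPS group protects the enol ether from protodesilylation by the acidic catalyst, which matters because the free ketone is achiral and the C1' information survives only as the position of the C4'=C5' double bond.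

Step 3
Reactants: 4 2,2,2-trifluoroethyl (R)-4-(triisopropylsilyloxy)cyclohex-3-ene-1-carboxylate
Product: 5 (R)-N-methoxy-N-methyl-4-(triisopropylsilyloxy)cyclohex-3-ene-1-carboxamide
Conditions: MeNHOMe·HCl, iPrMgCl, THF, −20 °C; then 4, −20 °C
Reagents that add atoms: N,O-dimethylhydroxylamine hydrochloride, CNOC.Cl
Why: Acyl substitution of the activated ester by the preformed magnesium amide (Weinreb amide synthesis) is fast in the cold, leaves C1'–H and the enol ether untouched, and installs an acyl group that is less acidic at C1', inert in steps 4–8 and reducible to the aldehyde without over-reduction.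

Step 4
Reactants: 5 (R)-N-methoxy-N-methyl-4-(triisopropylsilyloxy)cyclohex-3-ene-1-carboxamide
Product: 6 (1R,3S)-3-bromo-N-methoxy-N-methyl-4-oxocyclohexane-1-carboxamide (bromine axial, trans to the amide; accompanied by some of its C5' epimer, which is not removed)
Conditions: NBS, NaHCO3 (buffer), THF–H2O, −20 → 0 °C
Reagents that add atoms: N-bromosuccinimide, O=C1CCC(=O)N1Br
Why: In this electrophilic α-bromination of a silyl enol ether, bromine can enter only at C5', the nucleophilic carbon of the C4'=C5' unit, and the stereoelectronically preferred axial attack anti to the pseudo-equatorial amide should give mainly the trans bromide, whose C5' configuration does not matter because step 5 erases it.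

Step 5
Reactants: 6 (1R,3S)-3-bromo-N-methoxy-N-methyl-4-oxocyclohexane-1-carboxamide (with its C5' epimer)
Product: 7 (R)-3-bromo-4-(tert-butyldimethylsilyloxy)-N-methoxy-N-methylcyclohex-3-ene-1-carboxamide
Conditions: TBSOTf, iPr2NEt, CH2Cl2, −20 → 0 °C
Reagents that add atoms: tert-butyldimethylsilyl triflate, CC(C)(C)[Si](C)(C)OS(=O)(=O)C(F)(F)F
Why: Soft enolisation with a silyl triflate and a hindered amine should remove the more acidic, bromine-bearing C5'–H and funnel both C5' epimers into one tetrasubstituted bromo enol ether, and the absence of HBr and free bromide prevents migration of bromine to C3', which would amount to racemisation.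

Step 6
Reactants: 7 (R)-3-bromo-4-(tert-butyldimethylsilyloxy)-N-methoxy-N-methylcyclohex-3-ene-1-carboxamide
Product: 8 (1R,3R)-3-bromo-N-methoxy-N-methyl-4-oxocyclohexane-1-carboxamide (bromine and amide cis, both equatorial)
Conditions: TBAF, AcOH, THF, −78 → −40 °C; cold pH 5 buffer
Reagents that add atoms: none
Why: Fluoride releases the bromo enolate, and acetic acid protonates it irreversibly in the cold (diastereoselective kinetic protonation), the proton entering C5' axially through a chair-like transition state on the face anti to the pseudo-equatorial C1' amide, which is the same bias that misplaced bromine in step 4, so bromine should end up equatorial and cis to C1' (5'R).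

Step 7
Reactants: 8 (1R,3R)-3-bromo-N-methoxy-N-methyl-4-oxocyclohexane-1-carboxamide
Product: 9 (1R,3R,4S)-3-bromo-4-hydroxy-N-methoxy-N,4-dimethylcyclohexane-1-carboxamide
Conditions: MeLi, ClTi(OiPr)3, Et2O, −40 °C; then 8, −40 → 0 °C
Reagents that add atoms: methyllithium, [Li]C (converted in the flask to methyltitanium triisopropoxide, C[Ti](OC(C)C)(OC(C)C)OC(C)C)
Why: The non-basic organotitanium reagent adds 1,2 to the ketone only, without enolisation or attack on the Weinreb amide, and being bulky it avoids the axial hydrogens at C2' and C6' and attacks equatorially, giving equatorial methyl and axial hydroxyl (4'S), a cis-bromohydrin that cannot close to an epoxide.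

Step 8
Reactants: 9 (1R,3R,4S)-3-bromo-4-hydroxy-N-methoxy-N,4-dimethylcyclohexane-1-carboxamide
Product: 10 (1R,3R,4S)-3-bromo-N-methoxy-N,4-dimethyl-4-(triethylsilyloxy)cyclohexane-1-carboxamide
Conditions: TESOTf, 2,6-lutidine, CH2Cl2, −78 → 0 °C
Reagents that add atoms: triethylsilyl triflate, CC[Si](CC)(CC)OS(=O)(=O)C(F)(F)F
Why: Silylation with a silyl triflate works on hindered tertiary alcohols, and it keeps an aluminium alkoxide from forming next to the C5' bromide in step 14, where ring contraction could follow.

Step 9
Reactants: 10 (1R,3R,4S)-3-bromo-N-methoxy-N,4-dimethyl-4-(triethylsilyloxy)cyclohexane-1-carboxamide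
Product: 11 (1R,3R,4S)-3-bromo-4-methyl-4-(triethylsilyloxy)cyclohexane-1-carbaldehyde
Conditions: iBu2AlH, THF, −78 °C; aq. potassium sodium tartrate
Reagents that add atoms: none
Why: Hydride reduction of a Weinreb amide stops at the chelated tetrahedral adduct, which gives the aldehyde only on work-up, and the secondary bromide and silyl ether are inert at this temperature.

Step 10
Reactants: 11 (1R,3R,4S)-3-bromo-4-methyl-4-(triethylsilyloxy)cyclohexane-1-carbaldehyde
Product: 12 {[(1S,2R,4R)-2-bromo-4-ethynyl-1-methylcyclohexyl]oxy}triethylsilane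
Conditions: dimethyl (1-diazo-2-oxopropyl)phosphonate, K2CO3, MeOH, 0 °C → rt
Reagents that add atoms: dimethyl (1-diazo-2-oxopropyl)phosphonate, COP(=O)(OC)C(=[N+]=[N-])C(C)=O
Why: Seyferth–Gilbert homologation with the Ohira–Bestmann reagent gives the terminal alkyne under mild carbonate conditions that spare bromide and silyl ether, and C1' is not at risk because it already sits in the thermodynamically preferred equatorial orientation.

Step 11
Reactants: 13 (S)-linalool, (3S)-3,7-dimethylocta-1,6-dien-3-ol
Product: 14 (3R,6S)-3-bromo-6-ethenyl-2,2,6-trimethyloxane (bromine and vinyl trans, both equatorial)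
Conditions: 2,4,4,6-tetrabromocyclohexa-2,5-dien-1-one, MeNO2, 0 °C → rt
Reagents that add atoms: 2,4,4,6-tetrabromocyclohexa-2,5-dien-1-one, BrC1=CC(Br)(Br)C=C(Br)C1=O
Why: In this bromonium-induced cycloetherification the electron-rich trisubstituted alkene reacts before the vinyl group and the tertiary hydroxyl opens the bromonium ion at its more substituted carbon (6-endo, Markovnikov) through a chair with bromine equatorial, so C6 is inherited from 13 while C3 forms on both alkene faces and the 3R isomer is separated by chromatography from its epimer and from oxolane isomers.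

Step 12
Reactants: 14 (3R,6S)-3-bromo-6-ethenyl-2,2,6-trimethyloxane
Product: 16 (2S,5R)-5-bromo-2,6,6-trimethyloxane-2-carbaldehyde, via secondary ozonide 15 (not isolated)
Conditions: O3, CH2Cl2, −78 °C; Me2S, −78 °C → rt
Reagents that add atoms: ozone, [O-][O+]=O
Why: Ozonolysis with reductive work-up cleaves the only alkene, and the resulting aldehyde has no α-hydrogen, so the quaternary centre cannot epimerise.

Step 13
Reactants: 16 (2S,5R)-5-bromo-2,6,6-trimethyloxane-2-carbaldehyde
Product: 17 (3R,6S)-3-bromo-6-[(E)-2-iodoethenyl]-2,2,6-trimethyloxane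
Conditions: CrCl2, CHI3, THF, 0 °C → rt
Reagents that add atoms: iodoform, IC(I)I
Why: Takai olefination with the geminal dichromium reagent gives (E)-iodoalkenes, most selectively from bulky aldehydes, and divalent chromium reduces an unactivated secondary bromide far more slowly than it reduces iodoform.

Step 14
Reactants: 12 {[(1S,2R,4R)-2-bromo-4-ethynyl-1-methylcyclohexyl]oxy}triethylsilane; 17 (3R,6S)-3-bromo-6-[(E)-2-iodoethenyl]-2,2,6-trimethyloxane
Product: 19 {[(1S,2R,4R)-2-bromo-4-{(2E,4E)-5-[(2S,5R)-5-bromo-2,6,6-trimethyloxan-2-yl]penta-2,4-dien-2-yl}-1-methylcyclohexyl]oxy}triethylsilane, via alkenyldimethylalane 18 (not isolated)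
Conditions: Me3Al, Cp2ZrCl2 (25 mol %), CH2Cl2, 0 °C → rt; volatiles removed; THF, 17, Pd(PPh3)4 (5 mol %), ZnCl2 (30 mol %), rt
Reagents that add atoms: trimethylaluminium, C[Al](C)C
Why: Zirconium-catalysed syn-methylalumination places methyl on Ca and aluminium on Cb on the same side, and the Negishi-type coupling at zerovalent palladium, with zinc as co-catalyst for the hindered alane, joins Cb to Cc with retention at both alkenes, leaves both alkyl bromides alone, and turns any enantiomeric impurity of either half into a separable diastereomer.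

Step 15
Reactants: 19 {[(1S,2R,4R)-2-bromo-4-{(2E,4E)-5-[(2S,5R)-5-bromo-2,6,6-trimethyloxan-2-yl]penta-2,4-dien-2-yl}-1-methylcyclohexyl]oxy}triethylsilane
Product: 20 (1S,2R,4R)-2-bromo-4-{(2E,4E)-5-[(2S,5R)-5-bromo-2,6,6-trimethyloxan-2-yl]penta-2,4-dien-2-yl}-1-methylcyclohexan-1-ol
Conditions: TBAF, AcOH, THF, 0 °C → rt
Reagents that add atoms: none
Why: Buffered fluoride desilylation avoids both the acid that could ionise the dienylic tertiary ether at C6 and a free alkoxide next to the C5' bromide.

Compound list
1 | but-3-en-2-one (methyl vinyl ketone) | CC(=O)C=C | starting material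
2 | 2-(triisopropylsilyloxy)buta-1,3-diene | C=CC(=C)O[Si](C(C)C)(C(C)C)C(C)C | intermediate
3 | 2,2,2-trifluoroethyl acrylate | C=CC(=O)OCC(F)(F)F | starting material
4 | 2,2,2-trifluoroethyl (R)-4-(triisopropylsilyloxy)cyclohex-3-ene-1-carboxylate | O=C(OCC(F)(F)F)[C@@H]1CCC(O[Si](C(C)C)(C(C)C)C(C)C)=CC1 | intermediate
5 | (R)-N-methoxy-N-methyl-4-(triisopropylsilyloxy)cyclohex-3-ene-1-carboxamide | CON(C)C(=O)[C@@H]1CCC(O[Si](C(C)C)(C(C)C)C(C)C)=CC1 | intermediate
6 | (1R,3S)-3-bromo-N-methoxy-N-methyl-4-oxocyclohexane-1-carboxamide | CON(C)C(=O)[C@@H]1CCC(=O)[C@@H](Br)C1 | intermediate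
7 | (R)-3-bromo-4-(tert-butyldimethylsilyloxy)-N-methoxy-N-methylcyclohex-3-ene-1-carboxamide | CON(C)C(=O)[C@@H]1CCC(O[Si](C)(C)C(C)(C)C)=C(Br)C1 | intermediate
8 | (1R,3R)-3-bromo-N-methoxy-N-methyl-4-oxocyclohexane-1-carboxamide | CON(C)C(=O)[C@@H]1CCC(=O)[C@H](Br)C1 | intermediate
9 | (1R,3R,4S)-3-bromo-4-hydroxy-N-methoxy-N,4-dimethylcyclohexane-1-carboxamide | CON(C)C(=O)[C@@H]1CC[C@](C)(O)[C@H](Br)C1 | intermediate
10 | (1R,3R,4S)-3-bromo-N-methoxy-N,4-dimethyl-4-(triethylsilyloxy)cyclohexane-1-carboxamide | CON(C)C(=O)[C@@H]1CC[C@](C)(O[Si](CC)(CC)CC)[C@H](Br)C1 | intermediate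
11 | (1R,3R,4S)-3-bromo-4-methyl-4-(triethylsilyloxy)cyclohexane-1-carbaldehyde | O=C[C@@H]1CC[C@](C)(O[Si](CC)(CC)CC)[C@H](Br)C1 | intermediate
12 | {[(1S,2R,4R)-2-bromo-4-ethynyl-1-methylcyclohexyl]oxy}triethylsilane | C#C[C@@H]1CC[C@](C)(O[Si](CC)(CC)CC)[C@H](Br)C1 | intermediate
13 | (S)-linalool, (3S)-3,7-dimethylocta-1,6-dien-3-ol | C=C[C@@](C)(O)CCC=C(C)C | starting material
14 | (3R,6S)-3-bromo-6-ethenyl-2,2,6-trimethyloxane | C=C[C@]1(C)CC[C@@H](Br)C(C)(C)O1 | intermediate
15 | 3-[(2S,5R)-5-bromo-2,6,6-trimethyloxan-2-yl]-1,2,4-trioxolane (secondary ozonide, not isolated) | C1OOC(O1)[C@]2(C)CC[C@@H](Br)C(C)(C)O2 | intermediate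
16 | (2S,5R)-5-bromo-2,6,6-trimethyloxane-2-carbaldehyde | O=C[C@]1(C)CC[C@@H](Br)C(C)(C)O1 | intermediate
17 | (3R,6S)-3-bromo-6-[(E)-2-iodoethenyl]-2,2,6-trimethyloxane | I/C=C/[C@]1(C)CC[C@@H](Br)C(C)(C)O1 | intermediate
18 | {(1E)-2-[(1R,3R,4S)-3-bromo-4-methyl-4-(triethylsilyloxy)cyclohexyl]prop-1-en-1-yl}dimethylalane (not isolated) | C[Al](C)/C=C(\C)[C@@H]1CC[C@](C)(O[Si](CC)(CC)CC)[C@H](Br)C1 | intermediate
19 | {[(1S,2R,4R)-2-bromo-4-{(2E,4E)-5-[(2S,5R)-5-bromo-2,6,6-trimethyloxan-2-yl]penta-2,4-dien-2-yl}-1-methylcyclohexyl]oxy}triethylsilane | C/C(=C\C=C\[C@]1(C)CC[C@@H](Br)C(C)(C)O1)[C@@H]1CC[C@](C)(O[Si](CC)(CC)CC)[C@H](Br)C1 | intermediate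
20 | (1S,2R,4R)-2-bromo-4-{(2E,4E)-5-[(2S,5R)-5-bromo-2,6,6-trimethyloxan-2-yl]penta-2,4-dien-2-yl}-1-methylcyclohexan-1-ol | C/C(=C\C=C\[C@]1(C)CC[C@@H](Br)C(C)(C)O1)[C@@H]1CC[C@](C)(O)[C@H](Br)C1 | target

Total step count: 15. Longest linear sequence: 12 (steps 1–10, 14, 15).

Steps most likely to fail

Step 5. Three things may go wrong.
- Enolisation may run toward C3' instead of C5', because the C5'–H of the axial bromide lies close to the carbonyl plane.
- The bromoketone may alkylate the amine.
- An allylic bromide isomer may ionise and let bromine move to C3', which lowers the enantiomeric purity.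

The fallback sets out from 1 and 3 and comes back at 8. It puts the bromine on the diene, so the cycloaddition itself delivers the bromo enol ether and no enolisation is needed. Compound 1 takes up Br2 (CH2Cl2, 0 °C) to give 3,4-dibromobutan-2-one F1. Et3N then eliminates HBr to give 3-bromobut-3-en-2-one F2, and TIPSOTf/Et3N gives 3-bromo-2-(triisopropylsilyloxy)buta-1,3-diene F3. Under the catalyst of step 2, F3 and 3 should form the same two ring bonds. The silyloxy group should outweigh bromine in directing para addition, giving 2,2,2-trifluoroethyl (R)-3-bromo-4-(triisopropylsilyloxy)cyclohex-3-ene-1-carboxylate F4. Amidation as in step 3 gives (R)-3-bromo-N-methoxy-N-methyl-4-(triisopropylsilyloxy)cyclohex-3-ene-1-carboxamide F5. This is the TIPS analogue of 7, and it is desilylated and protonated as in step 6 to reach 8.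

Step 6. The protonation may show poor facial selectivity, or the equatorial bromide may epimerise through acetate-mediated enolisation before the quench. The fallback sets out from 6 and comes back at 8, replacing kinetic control with thermodynamic control. The epimer mixture from step 4 is stirred with LiBr in DMF at rt, which makes step 5 unnecessary as well. Degenerate SN2 exchange of bromide at C5' interconverts the epimers without touching C3' or C1'. The polar medium favours the more polar diequatorial epimer 8, which is separated by chromatography, and recovered 6 is resubmitted.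

Step 11. Two things may go wrong: competing 5-exo closure to oxolanes, and no discrimination between the two faces of the trisubstituted alkene. The fallback sets out from 13 and comes back at 14, using divalent mercury as the electrophile instead of a bromonium source.
- Hg(OCOCF3)2 in MeCN at 0 °C brings about a reversible, strictly Markovnikov oxymercuration that should close only the oxane, giving [(3R,6S)-6-ethenyl-2,2,6-trimethyloxan-3-yl]mercury trifluoroacetate F6.
- Aqueous KBr converts this to crystalline [(3R,6S)-6-ethenyl-2,2,6-trimethyloxan-3-yl]mercury bromide F7, and the C3 epimers are separated by crystallisation at this stage.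
- Polar bromodemercuration (Br2, LiBr, pyridine, O2 atmosphere, 0 °C) replaces mercury by bromine with retention to give 14.

Further compounds
F1 | step 5 | 3,4-dibromobutan-2-one | CC(=O)C(Br)CBr
F2 | step 5 | 3-bromobut-3-en-2-one | CC(=O)C(Br)=C
F3 | step 5 | 3-bromo-2-(triisopropylsilyloxy)buta-1,3-diene | C=C(Br)C(=C)O[Si](C(C)C)(C(C)C)C(C)C
F4 | step 5 | 2,2,2-trifluoroethyl (R)-3-bromo-4-(triisopropylsilyloxy)cyclohex-3-ene-1-carboxylate | O=C(OCC(F)(F)F)[C@@H]1CCC(O[Si](C(C)C)(C(C)C)C(C)C)=C(Br)C1
F5 | step 5 | (R)-3-bromo-N-methoxy-N-methyl-4-(triisopropylsilyloxy)cyclohex-3-ene-1-carboxamide | CON(C)C(=O)[C@@H]1CCC(O[Si](C(C)C)(C(C)C)C(C)C)=C(Br)C1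
F0 | step 6 | none | none
F6 | step 11 | [(3R,6S)-6-ethenyl-2,2,6-trimethyloxan-3-yl]mercury trifluoroacetate | C=C[C@]1(C)CC[C@@H]([Hg]OC(=O)C(F)(F)F)C(C)(C)O1
F7 | step 11 | [(3R,6S)-6-ethenyl-2,2,6-trimethyloxan-3-yl]mercury bromide | C=C[C@]1(C)CC[C@@H]([Hg]Br)C(C)(C)O1
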